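**Retrosynthetic overview**
1. The last step closes azepine ring C and aminobutenolide ring D together: a pyrrolidine amino aldehyde condenses with pyruvic acid (N–C5, C6–Cα and O–C5 bonds).
2. Pendant lactone ring E comes from Felkin–Anh reduction of a γ-keto ester, made by acylating a Roche-type zinc homoenolate with the C3 carboxyl group.
3. Spirolactone ring B comes from Felkin–Anh addition of a C5–C8 acetal Grignard reagent to a γ-keto acid.
4. Key bond C9a–C9: trans-selective α-lithiation of O-silyl N-Boc-L-prolinol gives an α-amino carbanion (an iminium carbon with reversed polarity), which is acylated by (R)-methylsuccinic anhydride.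
5. Ring order: pyrrolidine A (from L-prolinol), then spirolactone B, then pendant lactone E, then rings C and D in one operation.

Atom labels follow the pyrrolo[1,2-a]azepine core (C1–C3, N4, C5–C9, C9a); C5 is the N,O-acetal carbon and C9 the spiro carbon.

Assumption: the C5 N,O-acetal forms under thermodynamic control and the required (5S) epimer is taken to be the more stable one.

**Step 1**
Reactants: 1 N-Boc-L-prolinol
Product: 2 tert-butyl (2S)-2-{[(tert-butyldimethylsilyl)oxy]methyl}pyrrolidine-1-carboxylate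
Conditions: TBSCl, imidazole, DMF, rt
Reagents that add atoms: tert-butyldimethylsilyl chloride, CC(C)(C)[Si](C)(C)Cl
Why: Imidazole-promoted silylation of the primary alcohol (silyl ether protection) removes the acidic O–H before the organolithium step, and the (S) centre that becomes C3 is carried over unchanged from L-prolinol.

**Step 2**
Reactants: 3 (R)-methylsuccinic acid
Product: 4 (R)-methylsuccinic anhydride
Conditions: AcCl, reflux; distil
Reagents that add atoms: none
Why: Acetyl chloride dehydrates the 1,4-diacid to the five-membered cyclic anhydride (cyclodehydration via a mixed anhydride) under acidic, non-enolising conditions, so the (R) centre that becomes the α-carbon of the spirolactone is retained.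

**Step 3**
Reactants: 2 O-TBS N-Boc-L-prolinol; 4 (R)-methylsuccinic anhydride
Product: 6 (2R)-4-[(2S,5S)-1-Boc-5-(TBSOCH2)pyrrolidin-2-yl]-2-methyl-4-oxobutanoic acid, via trans-5-lithio carbamate 5 (not isolated)
Conditions: s-BuLi, TMEDA, Et2O, −78 °C, 3 h; cannulate into 4 (3 equiv), THF, −78 °C; AcOH quench
Reagents that add atoms: none
Why: Proposed new method: Boc-directed α-lithiation (Beak-type, complex-induced proximity) turns the future C9a, a carbon that normally reacts as an electrophilic iminium carbon, into a configurationally stable dipole-stabilised carbanion that is formed and substituted with retention on the face trans to the C2 substituent (hence 9aS), and inverse addition to excess anhydride should open the less hindered CH2-flanked carbonyl to a ketone carboxylate that resists a second addition, the closest known reactions being the trapping of 2-lithio-N-Boc-pyrrolidines with CO2 or Weinreb amides and the opening of succinic anhydrides by Grignard reagents to γ-keto acids.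

**Step 4**
Reactants: 6 γ-keto acid; 7 2-(3-chloropropyl)-1,3-dioxolane
Product: 10 tert-butyl (2S,5S)-2-(TBSOCH2)-5-{(2S,4R)-2-[3-(1,3-dioxolan-2-yl)propyl]-4-methyl-5-oxooxolan-2-yl}pyrrolidine-1-carboxylate, via Grignard reagent 8 (not isolated), via hydroxy acid 9 (not isolated)
Conditions: 7, Mg, THF, 50 °C; add 6 to 8 (3 equiv), THF, −78 → −20 °C; AcOH quench; PPTS (cat.), CH2Cl2, rt
Reagents that add atoms: none
Why: Grignard addition to a γ-keto carboxylate followed by acid-induced γ-lactonisation (the classical keto acid to lactone sequence) builds the spiro centre, and Felkin–Anh control at the N-Boc α-amino ketone (carbamate nitrogen anti to the nucleophile, attack past C9a–H) delivers the C8 chain to the face that gives 9S.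

**Step 5**
Reactants: 10 silyl ether spirolactone
Product: 11 tert-butyl (2S,5S)-2-{(2S,4R)-2-[3-(1,3-dioxolan-2-yl)propyl]-4-methyl-5-oxooxolan-2-yl}-5-(hydroxymethyl)pyrrolidine-1-carboxylate
Conditions: TBAF, AcOH (1:1), THF, rt
Reagents that add atoms: none
Why: Fluoride-mediated desilylation driven by Si–F bond formation, buffered with acetic acid so that no free alkoxide can attack the Boc group or the lactone, frees the primary alcohol without touching a stereocentre.

**Step 6**
Reactants: 11 primary alcohol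
Product: 12 (2S,5S)-1-Boc-5-{(2S,4R)-2-[3-(1,3-dioxolan-2-yl)propyl]-4-methyl-5-oxooxolan-2-yl}pyrrolidine-2-carboxylic acid
Conditions: TEMPO (cat.), PhI(OAc)2, MeCN/aq. pH 7 phosphate buffer, rt
Reagents that add atoms: water, O
Why: Oxoammonium (TEMPO) catalysed oxidation with PhI(OAc)2 as terminal oxidant takes the primary alcohol through the aldehyde hydrate to the acid under near-neutral conditions, which leaves the urethane-protected α-centre (C3), the acetal and the lactone untouched.

**Step 7**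
Reactants: 12 carboxylic acid; 13 methyl (R)-3-bromo-2-methylpropanoate
Product: 16 methyl (2S)-4-[(2S,5S)-1-Boc-5-{(2S,4R)-2-[3-(1,3-dioxolan-2-yl)propyl]-4-methyl-5-oxooxolan-2-yl}pyrrolidin-2-yl]-2-methyl-4-oxobutanoate, via bromozinc homoenolate 14 (not isolated), via acid chloride 15 (not isolated)
Conditions: 13, Zn dust (TMSCl-activated), THF/DMA, 45 °C; 12, 1-chloro-N,N,2-trimethylprop-1-en-1-amine, CH2Cl2, 0 °C; then 14, Pd(PPh3)4 (5 mol %), THF, 0 °C → rt
Reagents that add atoms: none
Why: Palladium-catalysed acylation of a β-zincio ester (Negishi-type ketone synthesis with a zinc homoenolate, the ester β-carbon acting as donor instead of acceptor) joins the C3 carbonyl to the three-carbon lactone unit under neutral conditions in which neither the Boc-protected α-centre nor the ester α-methyl centre can enolise, so both are carried in with their (S) configuration.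

**Step 8**
Reactants: 16 γ-keto ester
Product: 18 tert-butyl (2S,5S)-2-{(2S,4R)-2-[3-(1,3-dioxolan-2-yl)propyl]-4-methyl-5-oxooxolan-2-yl}-5-[(2S,4S)-4-methyl-5-oxooxolan-2-yl]pyrrolidine-1-carboxylate, via hydroxy ester 17 (not isolated)
Conditions: LiBH(s-Bu)3, THF, −78 °C; AcOH quench; PPTS (cat.), PhMe, 60 °C
Reagents that add atoms: none
Why: Felkin–Anh reduction of the N-Boc α-amino ketone by the bulky borohydride (hydride anti to the carbamate nitrogen and past C3–H) gives the syn (S) carbinol, which closes onto the methyl ester on mild acid treatment (lactonisation), while the existing lactone and the acetal survive at −78 °C.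

**Step 9**
Reactants: 18 N-Boc bis-lactone acetal; 19 pyruvic acid
Product: 22 target CNP0155196.1, via amino aldehyde 20 (not isolated), via bicyclic enamine 21 (not isolated)
Conditions: TFA, CH2Cl2, H2O (2 equiv), 0 °C → rt; evaporate; Et3N (1.1 equiv), 4 Å MS, PhMe, rt; 19 (2 equiv), rt → 90 °C
Reagents that add atoms: none
Why: Proposed new method: acid removes Boc and the dioxolane, the amino aldehyde closes to the seven-membered enamine, whose nucleophilic C6 adds to the ketone of pyruvic acid in an acid-assisted enamine aldol, after which the carboxylate traps the C5 iminium ion and E1cB loss of water through the enamine gives the conjugated aminobutenolide, C5 equilibrating through the ring-opened iminium carboxylate to the more stable (5S) N,O-acetal, the closest known reaction being the secondary-amine-mediated condensation of α-methylene aldehydes with glyoxylic acid to 5-amino- and 5-hydroxy-2(5H)-furanones.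

**Compound list**
1 | N-Boc-L-prolinol, tert-butyl (2S)-2-(hydroxymethyl)pyrrolidine-1-carboxylate | OC[C@@H]1CCCN1C(=O)OC(C)(C)C | starting material
2 | tert-butyl (2S)-2-{[(tert-butyldimethylsilyl)oxy]methyl}pyrrolidine-1-carboxylate | CC(C)(C)[Si](C)(C)OC[C@@H]1CCCN1C(=O)OC(C)(C)C | intermediate
3 | (R)-methylsuccinic acid, (2R)-2-methylbutanedioic acid | OC(=O)C[C@@H](C)C(=O)O | starting material
4 | (R)-methylsuccinic anhydride, (3R)-3-methyloxolane-2,5-dione | O=C1C[C@@H](C)C(=O)O1 | intermediate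
5 | trans-5-lithio derivative of 2 (Li on the future C9a, trans to CH2OTBS) | [Li][C@@H]1CC[C@@H](CO[Si](C)(C)C(C)(C)C)N1C(=O)OC(C)(C)C | intermediate
6 | (2R)-4-[(2S,5S)-1-Boc-5-(TBSOCH2)pyrrolidin-2-yl]-2-methyl-4-oxobutanoic acid | OC(=O)[C@H](C)CC(=O)[C@@H]1CC[C@@H](CO[Si](C)(C)C(C)(C)C)N1C(=O)OC(C)(C)C | intermediate
7 | 2-(3-chloropropyl)-1,3-dioxolane | ClCCCC1OCCO1 | starting material
8 | [3-(1,3-dioxolan-2-yl)propyl]magnesium chloride | Cl[Mg]CCCC1OCCO1 | intermediate
9 | (2R,4S)-4-[(2S,5S)-1-Boc-5-(TBSOCH2)pyrrolidin-2-yl]-7-(1,3-dioxolan-2-yl)-4-hydroxy-2-methylheptanoic acid | OC(=O)[C@H](C)C[C@@](O)(CCCC1OCCO1)[C@@H]2CC[C@@H](CO[Si](C)(C)C(C)(C)C)N2C(=O)OC(C)(C)C | intermediate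
10 | tert-butyl (2S,5S)-2-(TBSOCH2)-5-{(2S,4R)-2-[3-(1,3-dioxolan-2-yl)propyl]-4-methyl-5-oxooxolan-2-yl}pyrrolidine-1-carboxylate | O1CCOC1CCC[C@]2(C[C@@H](C)C(=O)O2)[C@@H]3CC[C@@H](CO[Si](C)(C)C(C)(C)C)N3C(=O)OC(C)(C)C | intermediate
11 | tert-butyl (2S,5S)-2-{(2S,4R)-2-[3-(1,3-dioxolan-2-yl)propyl]-4-methyl-5-oxooxolan-2-yl}-5-(hydroxymethyl)pyrrolidine-1-carboxylate | O1CCOC1CCC[C@]2(C[C@@H](C)C(=O)O2)[C@@H]3CC[C@@H](CO)N3C(=O)OC(C)(C)C | intermediate
12 | (2S,5S)-1-Boc-5-{(2S,4R)-2-[3-(1,3-dioxolan-2-yl)propyl]-4-methyl-5-oxooxolan-2-yl}pyrrolidine-2-carboxylic acid | O1CCOC1CCC[C@]2(C[C@@H](C)C(=O)O2)[C@@H]3CC[C@@H](C(=O)O)N3C(=O)OC(C)(C)C | intermediate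
13 | methyl (R)-3-bromo-2-methylpropanoate | BrC[C@H](C)C(=O)OC | starting material
14 | bromo[(2R)-3-methoxy-2-methyl-3-oxopropyl]zinc | Br[Zn]C[C@H](C)C(=O)OC | intermediate
15 | acid chloride of 12, tert-butyl (2S,5S)-2-(chlorocarbonyl)-5-{(2S,4R)-2-[3-(1,3-dioxolan-2-yl)propyl]-4-methyl-5-oxooxolan-2-yl}pyrrolidine-1-carboxylate | O1CCOC1CCC[C@]2(C[C@@H](C)C(=O)O2)[C@@H]3CC[C@@H](C(=O)Cl)N3C(=O)OC(C)(C)C | intermediate
16 | methyl (2S)-4-[(2S,5S)-1-Boc-5-{(2S,4R)-2-[3-(1,3-dioxolan-2-yl)propyl]-4-methyl-5-oxooxolan-2-yl}pyrrolidin-2-yl]-2-methyl-4-oxobutanoate | O1CCOC1CCC[C@]2(C[C@@H](C)C(=O)O2)[C@@H]3CC[C@@H](C(=O)C[C@H](C)C(=O)OC)N3C(=O)OC(C)(C)C | intermediate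
17 | methyl (2S,4S)-4-[(2S,5S)-1-Boc-5-{(2S,4R)-2-[3-(1,3-dioxolan-2-yl)propyl]-4-methyl-5-oxooxolan-2-yl}pyrrolidin-2-yl]-4-hydroxy-2-methylbutanoate | O1CCOC1CCC[C@]2(C[C@@H](C)C(=O)O2)[C@@H]3CC[C@@H]([C@@H](O)C[C@H](C)C(=O)OC)N3C(=O)OC(C)(C)C | intermediate
18 | tert-butyl (2S,5S)-2-{(2S,4R)-2-[3-(1,3-dioxolan-2-yl)propyl]-4-methyl-5-oxooxolan-2-yl}-5-[(2S,4S)-4-methyl-5-oxooxolan-2-yl]pyrrolidine-1-carboxylate | O1CCOC1CCC[C@]2(C[C@@H](C)C(=O)O2)[C@@H]3CC[C@@H]([C@@H]4C[C@H](C)C(=O)O4)N3C(=O)OC(C)(C)C | intermediate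
19 | pyruvic acid | CC(=O)C(=O)O | starting material
20 | 4-{(2S,4R)-4-methyl-2-[(2S,5S)-5-[(2S,4S)-4-methyl-5-oxooxolan-2-yl]pyrrolidin-2-yl]-5-oxooxolan-2-yl}butanal | O=CCCC[C@]2(C[C@@H](C)C(=O)O2)[C@@H]3CC[C@@H]([C@@H]4C[C@H](C)C(=O)O4)N3 | intermediate
21 | (3S,9S,9aS)-2,3,7,8,9,9a-hexahydro-1H-pyrrolo[1,2-a]azepine enamine (C5=C6) with the (R)-α-methyl spirolactone at C9 and the (2S,4S)-4-methyl-5-oxooxolan-2-yl group at C3 | C1=CCC[C@]2(C[C@@H](C)C(=O)O2)[C@@H]3CC[C@@H]([C@@H]4C[C@H](C)C(=O)O4)N13 | intermediate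
22 | CNP0155196.1: (3S,5S,9S,9aS) pyrrolo[1,2-a]azepine with the α-methylbutenolide fused at C5–C6 (lactone O on C5), the (R)-α-methyl spirolactone at C9 and the (2S,4S)-4-methyl-5-oxooxolan-2-yl group at C3 | CC1=C2CC[C@]3(C[C@@H](C)C(=O)O3)[C@@H]3CC[C@@H]([C@@H]4C[C@H](C)C(=O)O4)N3[C@H]2OC1=O | target

**Count**
Total step count: 9. Longest linear sequence: 8 (steps 1, 3, 4, 5, 6, 7, 8, 9 from compound 1); step 2 is a one-step side branch.

**Three steps most likely to fail**

Step 3 (acylation of the α-amino organolithium by the anhydride). The risks are deprotonation of the anhydride, double addition and attack at the wrong carbonyl. The fallback sets out from 2 and comes back at 10. Carbanion 5 is generated as before but trapped with CO2, a well-established trapping, to give the trans carboxylic acid F1. F1 is converted with 1-chloro-N,N,2-trimethylprop-1-en-1-amine into the acid chloride F2. F2 is coupled under Pd(PPh3)4 catalysis with the bromozinc homoenolate F3, made from methyl (S)-3-bromo-2-methylpropanoate and zinc dust, to give the keto methyl ester F4. Addition of Grignard reagent 8 to F4 then gives an alkoxide that lactonises onto the methyl ester and delivers 10 directly. In this variant the C9a–C9 bond comes from the carbanion and CO2, and the C9–CH2 bond from homoenolate acylation.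

Step 4 (facial selectivity at C9). If magnesium chelation between the Boc carbonyl and the ketone overrides the Felkin–Anh preference, the C9 epimer results. The fallback sets out from 2 and comes back at 10, and swaps the two carbon partners so that a chelate-controlled attack gives 9S. Carbanion 5 is trapped with DMF to give the trans aldehyde F5. Grignard reagent 8 adds to give the secondary alcohol F6, whose carbinol configuration is irrelevant. Dess–Martin periodinane gives the ketone F7. The dichloro(isopropoxy)titanium homoenolate F8 is prepared from methyl (S)-3-bromo-2-methylpropanoate by zinc insertion (the zinc reagent is F3) and transmetalation with TiCl3(OiPr). F8 adds to F7 from the face past C9a–H under chelation, and the alkoxide closes onto the ester to give 10.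

Step 9 (one-flask enamine and pyruvic acid annulation). The main risk is that pyruvic acid reacts through its enol at the C5 iminium carbon (Mannich) instead of being attacked at its ketone by C6. The fallback sets out from 18 and comes back at 22, and makes the C6–Cα bond before any iminium ion exists. PPTS in wet acetone hydrolyses only the dioxolane to give the N-Boc aldehyde F9. TBSOTf and Et3N convert F9 into the silyl enol ether F10. A Mukaiyama aldol addition of F10 to tert-butyl pyruvate (BF3·OEt2, CH2Cl2, −78 °C) gives the α-hydroxy ester aldehyde F11. TFA then removes Boc and the tert-butyl ester, and warming the buffered amino aldehyde acid closes rings C and D by iminium formation, E1cB loss of water and lactonisation to give 22.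

**Further compounds**
F1 | step 3 | (2S,5S)-1-Boc-5-(TBSOCH2)pyrrolidine-2-carboxylic acid | OC(=O)[C@@H]1CC[C@@H](CO[Si](C)(C)C(C)(C)C)N1C(=O)OC(C)(C)C
F2 | step 3 | tert-butyl (2S,5S)-2-(TBSOCH2)-5-(chlorocarbonyl)pyrrolidine-1-carboxylate | ClC(=O)[C@@H]1CC[C@@H](CO[Si](C)(C)C(C)(C)C)N1C(=O)OC(C)(C)C
F3 | step 3 | bromo[(2S)-3-methoxy-2-methyl-3-oxopropyl]zinc | Br[Zn]C[C@@H](C)C(=O)OC
F4 | step 3 | methyl (2R)-4-[(2S,5S)-1-Boc-5-(TBSOCH2)pyrrolidin-2-yl]-2-methyl-4-oxobutanoate | COC(=O)[C@H](C)CC(=O)[C@@H]1CC[C@@H](CO[Si](C)(C)C(C)(C)C)N1C(=O)OC(C)(C)C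
F5 | step 4 | tert-butyl (2S,5S)-2-(TBSOCH2)-5-formylpyrrolidine-1-carboxylate | O=C[C@@H]1CC[C@@H](CO[Si](C)(C)C(C)(C)C)N1C(=O)OC(C)(C)C
F6 | step 4 | tert-butyl (2S,5S)-2-(TBSOCH2)-5-[4-(1,3-dioxolan-2-yl)-1-hydroxybutyl]pyrrolidine-1-carboxylate (carbinol epimers) | OC(CCCC1OCCO1)[C@@H]2CC[C@@H](CO[Si](C)(C)C(C)(C)C)N2C(=O)OC(C)(C)C
F7 | step 4 | tert-butyl (2S,5S)-2-(TBSOCH2)-5-[4-(1,3-dioxolan-2-yl)butanoyl]pyrrolidine-1-carboxylate | O=C(CCCC1OCCO1)[C@@H]2CC[C@@H](CO[Si](C)(C)C(C)(C)C)N2C(=O)OC(C)(C)C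
F8 | step 4 | dichloro(propan-2-yloxy)[(2S)-3-methoxy-2-methyl-3-oxopropyl]titanium | CC(C)O[Ti](Cl)(Cl)C[C@@H](C)C(=O)OC
F9 | step 9 | tert-butyl (2S,5S)-2-[(2S,4R)-4-methyl-5-oxo-2-(4-oxobutyl)oxolan-2-yl]-5-[(2S,4S)-4-methyl-5-oxooxolan-2-yl]pyrrolidine-1-carboxylate | O=CCCC[C@]2(C[C@@H](C)C(=O)O2)[C@@H]3CC[C@@H]([C@@H]4C[C@H](C)C(=O)O4)N3C(=O)OC(C)(C)C
F10 | step 9 | tert-butyldimethylsilyl enol ether of F9 (E/Z mixture at C5=C6) | CC(C)(C)[Si](C)(C)OC=CCC[C@]2(C[C@@H](C)C(=O)O2)[C@@H]3CC[C@@H]([C@@H]4C[C@H](C)C(=O)O4)N3C(=O)OC(C)(C)C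
F11 | step 9 | tert-butyl 3-formyl-2-hydroxy-2-methyl-5-[(2S,4R)-4-methyl-5-oxo-2-{(2S,5S)-1-Boc-5-[(2S,4S)-4-methyl-5-oxooxolan-2-yl]pyrrolidin-2-yl}oxolan-2-yl]pentanoate (mixture at the two new centres) | O=CC(CC[C@]2(C[C@@H](C)C(=O)O2)[C@@H]3CC[C@@H]([C@@H]4C[C@H](C)C(=O)O4)N3C(=O)OC(C)(C)C)C(C)(O)C(=O)OC(C)(C)C
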